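**Plan**

1. Locants used here: ring B (cyclooctene) is C1(=CH2)–C2–C3–C4(H)–C5=C6(CH3)–C7(H)–C8(H); ring A is C4, C5, C16, C17, C18(CH3); ring C is C7, C8, C9, C10(CH3), C11, C12; ring D is C10, C11, C13(i-Pr), C14, C15(OH).
2. Retrosynthesis: C1=CH2 is taken back to a C1 ketone, and ring C is cut at C8–C9 (aldol condensation, then reduction). This exposes O=C1–C8–C7–C6=C5, a γ,δ-unsaturated ketone that spans rings B and A with the B/C fusion bond C7–C8 at its centre; a Claisen transform cuts that bond and leads to a C1–O–C5 enol ether, i.e. a δ-lactone fused to ring A.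
3. The lactone is cut at C5–C6 into a cis-2,3-disubstituted cyclopentanone (ring A, 6) and an (E)-alkenyl iodide that carries ring D with its two trans arms (19).
4. Forward: rings A and D come from purchased cyclopentenones. They are joined at C5–C6 with lactonisation; methylenation and Claisen ring expansion close ring B; aldol condensation closes ring C; reduction, methylenation and desilylation finish.
5. Stereochemistry: C4/C18 come from a CBS reduction relayed by an OH-directed hydrogenation. C13 is bought and relayed to C11, C10 and C15 by anti additions and a directed reduction. The C5 carbinol centre (set by ring A) is transferred to C7 in the Claisen step, and C8 is set by equilibration.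

Key step: step 16

Assumption: 1, 7, (3-ethoxy-3-oxopropyl)zinc bromide (THF solution) and tributyl(propa-1,2-dien-1-yl)stannane are taken as purchased; ketone 6 is used crude at once because its cis C4/C18 relationship is the less stable one.
Abbreviation: RD = (1S,2S,3R,5S)-3-[(tert-butyldimethylsilyl)oxy]-2-methyl-5-(propan-2-yl)-2-{[(triethylsilyl)oxy]methyl}cyclopentyl.

**West fragment (ring A)**

Step 1
Reactants: 1 3-methylcyclopent-2-en-1-one
Product: 2 2-iodo-3-methylcyclopent-2-en-1-one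
Conditions: I2, pyridine/CH2Cl2 (1:1), 0 °C to rt
Reagents that add atoms: iodine (II)
Why: α-Iodination of the enone by conjugate addition of pyridine, iodination of the enolate and elimination should give the α-iodoenone; no stereocenter is formed.

Step 2
Reactants: 2 2-iodo-3-methylcyclopent-2-en-1-one
Product: 3 ethyl 3-(2-methyl-5-oxocyclopent-1-en-1-yl)propanoate
Conditions: BrZnCH2CH2CO2Et (0.5 M in THF), PdCl2(dppf) (5 mol %), THF, 40 °C
Reagents that add atoms: (3-ethoxy-3-oxopropyl)zinc bromide (CCOC(=O)CC[Zn]Br)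
Why: Negishi cross-coupling of the α-iodoenone with the ester-tolerant zinc homoenolate should install the C3–C2–C1 chain on C4.

Step 3
Reactants: 3 ethyl 3-(2-methyl-5-oxocyclopent-1-en-1-yl)propanoate
Product: 4 ethyl 3-[(5S)-5-hydroxy-2-methylcyclopent-1-en-1-yl]propanoate
Conditions: (R)-Me-CBS oxazaborolidine (10 mol %), catecholborane, toluene, −78 °C
Reagents that add atoms: none
Why: Corey–Bakshi–Shibata reduction, with the substituted alkene carbon acting as the large group, should give the (S)-allylic alcohol and leave the ester untouched.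

Step 4
Reactants: 4 ethyl 3-[(5S)-5-hydroxy-2-methylcyclopent-1-en-1-yl]propanoate
Product: 5 ethyl 3-[(1S,2S,5S)-2-hydroxy-5-methylcyclopentyl]propanoate
Conditions: H2 (1 atm), [Ir(cod)(PCy3)(py)]PF6 (5 mol %), CH2Cl2, rt
Reagents that add atoms: none
Why: Hydroxyl-directed hydrogenation of the tetrasubstituted alkene should deliver both hydrogens from the OH face, so the C4 chain and the C18 methyl end up cis to each other and trans to OH.

Step 5
Reactants: 5 ethyl 3-[(1S,2S,5S)-2-hydroxy-5-methylcyclopentyl]propanoate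
Product: 6 ethyl 3-[(1S,2S)-2-methyl-5-oxocyclopentyl]propanoate
Conditions: Dess–Martin periodinane, NaHCO3, CH2Cl2, 0 °C
Reagents that add atoms: none
Why: Buffered Dess–Martin oxidation should give the ketone without epimerising the kinetically set cis C4/C18 pair.

**East fragment (ring D)**

Step 6
Reactants: 7 (R)-4-[(tert-butyldimethylsilyl)oxy]cyclopent-2-en-1-one
Product: 9 (S)-4-(propan-2-yl)cyclopent-2-en-1-one, via trans-3-isopropyl-4-silyloxycyclopentanone 8 (not isolated)
Conditions: i-PrMgCl, CuBr·SMe2 (20 mol %), THF, −40 °C; aq NH4Cl; then DBU, CH2Cl2, rt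
Reagents that add atoms: isopropylmagnesium chloride (CC(C)[Mg]Cl)
Why: Copper-catalysed conjugate addition anti to the silyloxy group followed by E1cB loss of silanolate should transfer the purchased chirality to C13.

Step 7
Reactants: 9 (S)-4-(propan-2-yl)cyclopent-2-en-1-one
Product: 10 (S)-2-iodo-4-(propan-2-yl)cyclopent-2-en-1-one
Conditions: I2, pyridine/CH2Cl2 (1:1), 0 °C to rt
Reagents that add atoms: iodine (II)
Why: The same addition–iodination–elimination α-iodination of an enone as in step 1 should apply; the γ-stereocenter is not touched.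

Step 8
Reactants: 10 (S)-2-iodo-4-(propan-2-yl)cyclopent-2-en-1-one
Product: 11 (S)-2-methyl-4-(propan-2-yl)cyclopent-2-en-1-one
Conditions: Me4Sn, Pd2(dba)3 (2.5 mol %), AsPh3, CuI (10 mol %), NMP, 60 °C
Reagents that add atoms: tetramethylstannane (C[Sn](C)(C)C)
Why: Stille methylation of the α-iodoenone runs without base, which should spare the epimerisable γ-stereocenter C13.

Step 9
Reactants: 11 (S)-2-methyl-4-(propan-2-yl)cyclopent-2-en-1-one
Product: 13 (2S,3S,4S)-2-(hydroxymethyl)-2-methyl-4-(propan-2-yl)-3-(prop-2-yn-1-yl)cyclopentan-1-one, via trichlorotitanium enolate 12 (not isolated)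
Conditions: H2C=C=CHSnBu3, TiCl4, CH2Cl2, −78 °C; then 1,3,5-trioxane, −78 to −30 °C; aq NaHCO3
Reagents that add atoms: tributyl(propa-1,2-dien-1-yl)stannane (C=C=C[Sn](CCCC)(CCCC)CCCC); 1,3,5-trioxane (C1OCOCO1)
Why: Lewis-acid conjugate propargylation (SE2′ attack of the allenylstannane) anti to the C13 isopropyl sets C11, and aldol capture of formaldehyde by the titanium enolate anti to the new propargyl group sets the quaternary C10.

Step 10
Reactants: 13 (2S,3S,4S)-2-(hydroxymethyl)-2-methyl-4-(propan-2-yl)-3-(prop-2-yn-1-yl)cyclopentan-1-one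
Product: 14 (1R,2S,3S,4S)-2-(hydroxymethyl)-2-methyl-4-(propan-2-yl)-3-(prop-2-yn-1-yl)cyclopentan-1-ol
Conditions: Me4NBH(OAc)3, MeCN/AcOH (1:1), −20 °C
Reagents that add atoms: none
Why: Evans–Saksena reduction delivers hydride within the alkoxyborohydride from the face of the CH2OH arm, so the C15 hydroxyl should come out trans to that arm and cis to the C10 methyl.

Step 11
Reactants: 14 (1R,2S,3S,4S)-2-(hydroxymethyl)-2-methyl-4-(propan-2-yl)-3-(prop-2-yn-1-yl)cyclopentan-1-ol
Product: 16 bis-silyl ether (primary OSiEt3 and secondary OSit-BuMe2), via mono-triethylsilyl ether 15 (not isolated)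
Conditions: TESCl (1.05 equiv), imidazole, CH2Cl2, −20 °C; then TBSOTf, 2,6-lutidine, 0 °C
Reagents that add atoms: chlorotriethylsilane (CC[Si](Cl)(CC)CC); tert-butyldimethylsilyl trifluoromethanesulfonate (CC(C)(C)[Si](C)(C)OS(=O)(=O)C(F)(F)F)
Why: Sequential silylation uses the higher reactivity of the primary alcohol toward the chlorosilane, then the silyl triflate for the hindered secondary alcohol.

Step 12
Reactants: 16 bis-silyl ether with terminal alkyne
Product: 17 bis-silyl ether with but-2-yn-1-yl arm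
Conditions: n-BuLi, THF, −78 °C; MeI, −78 °C to rt
Reagents that add atoms: iodomethane (CI)
Why: Alkylation of the lithium acetylide should give the methyl alkyne that carries C6 and its methyl.

Step 13
Reactants: 17 bis-silyl ether with but-2-yn-1-yl arm
Product: 19 (E)-alkenyl iodide (3-iodobut-2-en-1-yl arm), via alkenylzirconocene chloride 18 (not isolated)
Conditions: Cp2Zr(H)Cl (2.5 equiv), THF, 50 °C; then I2, 0 °C
Reagents that add atoms: iodine (II)
Why: Syn hydrozirconation, equilibrated by excess reagent to zirconium on the methyl-bearing carbon, followed by iodinolysis with retention should give the (E)-2-iodoalkene.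

**Union and completion**

Step 14
Reactants: 19 (E)-alkenyl iodide; 6 ethyl 3-[(1S,2S)-2-methyl-5-oxocyclopentyl]propanoate
Product: 22 cis-fused δ-lactone with C5–O and the (E)-C6=C7 alkenyl group on C5, via alkenyllithium 20 (not isolated), via lithium alkoxide 21 (not isolated)
Conditions: 19, t-BuLi (2.05 equiv), Et2O, −78 °C; then 6 premixed with LaCl3·2LiCl, THF, −78 °C to rt
Reagents that add atoms: none
Why: Iodine–lithium exchange keeps the alkene geometry, the lanthanum-promoted 1,2-addition should occur on the ketone face anti to the two cis substituents at C4 and C18, and the alkoxide, cis to the ester chain, lactonises.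

Step 15
Reactants: 22 cis-fused δ-lactone
Product: 23 exocyclic enol ether (2-methylidene pyran; the new CH2 is C8)
Conditions: Cp2TiMe2 (3 equiv), toluene, 70 °C, dark
Reagents that add atoms: dimethyltitanocene (C[Ti](C)(C1C=CC=C1)C1C=CC=C1)
Why: Petasis methylenation converts the lactone carbonyl into the enol ether without acid and tolerates the silyl ethers and the alkene.

Step 16
Reactants: 23 exocyclic enol ether
Product: 24 bicyclic cyclooct-4-enone (rings A and B; C1 ketone, C5=C6 alkene, C7 stereocenter)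
Conditions: toluene (0.01 M, trace Et3N, base-washed sealed tube), 180 °C
Reagents that add atoms: none
Why: Concerted [3,3] sigmatropic (Claisen) shift of the allyl vinyl ether C8=C1–O–C5–C6=C7: the C5–O bond breaks while C8–C7 forms, so the six-membered oxacycle is turned into the carbocyclic eight-membered ring B with the C1 ketone and the tetrasubstituted C5=C6 alkene. The closest known reaction type is the Claisen ring expansion of 2-methylidene-6-vinyltetrahydropyrans to cyclooct-4-enones. Ring B closes by a two-carbon ring expansion through a bicyclo[3.3.1]-like chair–chair transition state in which the alkenyl group is axial on the pyran chair. The new stereocenter C7 is set by 1,3-transfer of chirality from the C5 carbinol centre (fixed in step 14 by C4 and C18) together with the (E) geometry of the C6=C7 alkene, whose C12 substituent sits exo (pseudo-equatorial) and whose hydrogen points into the bicycle. The step needs chair over boat selectivity, which the small inward hydrogen at C7 should secure, and a cis ring alkene, which is enforced because the C2–C3–C4 tether keeps C4 on the same side of C5=C6 as C7.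

Step 17
Reactants: 24 bicyclic cyclooct-4-enone
Product: 25 keto aldehyde (C9 is CHO on the quaternary C10)
Conditions: (COCl)2, DMSO, CH2Cl2, −78 to −30 °C; then Et3N, −78 °C to rt
Reagents that add atoms: none
Why: Swern conditions cleave a primary triethylsilyl ether and oxidise it to the aldehyde in one operation, while the secondary tert-butyldimethylsilyl ether and the ketone should survive.

Step 18
Reactants: 25 keto aldehyde
Product: 27 tetracyclic enone (C8=C9 conjugated with the C1 ketone), via β-hydroxy ketone 26 (not isolated)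
Conditions: NaOMe, MeOH/THF, 0 to 50 °C
Reagents that add atoms: none
Why: Intramolecular aldol condensation closes ring C only from the C8 enolate (six-membered ring; the C2 enolate would give an eight-membered ring) onto the non-enolisable aldehyde, and the trans C10/C11 arms fix the trans C/D fusion.

Step 19
Reactants: 27 tetracyclic enone
Product: 29 tetracyclic ketone with trans B/C fusion, via lithium enolate 28 (not isolated)
Conditions: Li, NH3(l)/THF, −78 °C; NH4Cl; then NaOMe (cat.), MeOH, rt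
Reagents that add atoms: none
Why: Dissolving-metal conjugate reduction gives the C1 enolate, and protonation with methoxide equilibration should deliver the C8 epimer with C1 equatorial on the ring C chair, which avoids a 1,3-diaxial clash with the C10 methyl.

Step 20
Reactants: 29 tetracyclic ketone
Product: 30 silyl ether of the target (C1=CH2)
Conditions: Ph3PCH3Br, KOt-Bu, toluene, 80 °C
Reagents that add atoms: methyltriphenylphosphonium bromide (C[P+](c1ccccc1)(c1ccccc1)c1ccccc1.[Br-])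
Why: Wittig methylenation of the hindered ketone installs the exocyclic methylene; C8 is already the thermodynamic epimer, so the basic ylide should not change it.

Step 21
Reactants: 30 silyl ether of the target
Product: 31 target alcohol CNP0510481.1
Conditions: Bu4NF, THF, 50 °C
Reagents that add atoms: none
Why: Fluoride desilylation frees the C15 hydroxyl without affecting the two alkenes.

**Compound list**

1 | 3-methylcyclopent-2-en-1-one | CC1=CC(=O)CC1 | starting material
2 | 2-iodo-3-methylcyclopent-2-en-1-one | CC1=C(I)C(=O)CC1 | intermediate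
3 | ethyl 3-(2-methyl-5-oxocyclopent-1-en-1-yl)propanoate | CCOC(=O)CCC1=C(C)CCC1=O | intermediate
4 | ethyl 3-[(5S)-5-hydroxy-2-methylcyclopent-1-en-1-yl]propanoate | CCOC(=O)CCC1=C(C)CC[C@@H]1O | intermediate
5 | ethyl 3-[(1S,2S,5S)-2-hydroxy-5-methylcyclopentyl]propanoate | CCOC(=O)CC[C@@H]1[C@@H](O)CC[C@@H]1C | intermediate
6 | ethyl 3-[(1S,2S)-2-methyl-5-oxocyclopentyl]propanoate (cis) | CCOC(=O)CC[C@@H]1C(=O)CC[C@@H]1C | intermediate
7 | (R)-4-[(tert-butyldimethylsilyl)oxy]cyclopent-2-en-1-one | O=C1C=C[C@H](O[Si](C)(C)C(C)(C)C)C1 | starting material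
8 | (3S,4R)-4-[(tert-butyldimethylsilyl)oxy]-3-(propan-2-yl)cyclopentan-1-one | CC(C)[C@@H]1CC(=O)C[C@H]1O[Si](C)(C)C(C)(C)C | intermediate
9 | (S)-4-(propan-2-yl)cyclopent-2-en-1-one | O=C1C=C[C@H](C(C)C)C1 | intermediate
10 | (S)-2-iodo-4-(propan-2-yl)cyclopent-2-en-1-one | O=C1C(I)=C[C@H](C(C)C)C1 | intermediate
11 | (S)-2-methyl-4-(propan-2-yl)cyclopent-2-en-1-one | CC1=C[C@H](C(C)C)CC1=O | intermediate
12 | trichlorotitanium enolate of (3S,4S)-2-methyl-4-(propan-2-yl)-3-(prop-2-yn-1-yl)cyclopentanone | C#CC[C@H]1[C@H](C(C)C)CC(O[Ti](Cl)(Cl)Cl)=C1C | intermediate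
13 | (2S,3S,4S)-2-(hydroxymethyl)-2-methyl-4-(propan-2-yl)-3-(prop-2-yn-1-yl)cyclopentan-1-one | C#CC[C@H]1[C@H](C(C)C)CC(=O)[C@]1(C)CO | intermediate
14 | (1R,2S,3S,4S)-2-(hydroxymethyl)-2-methyl-4-(propan-2-yl)-3-(prop-2-yn-1-yl)cyclopentan-1-ol | C#CC[C@H]1[C@H](C(C)C)C[C@@H](O)[C@]1(C)CO | intermediate
15 | (1R,2S,3S,4S)-2-methyl-4-(propan-2-yl)-3-(prop-2-yn-1-yl)-2-{[(triethylsilyl)oxy]methyl}cyclopentan-1-ol | C#CC[C@H]1[C@H](C(C)C)C[C@@H](O)[C@]1(C)CO[Si](CC)(CC)CC | intermediate
16 | tert-butyl({(1R,2S,3S,4S)-2-methyl-4-(propan-2-yl)-3-(prop-2-yn-1-yl)-2-{[(triethylsilyl)oxy]methyl}cyclopentyl}oxy)dimethylsilane | C#CC[C@H]1[C@H](C(C)C)C[C@@H](O[Si](C)(C)C(C)(C)C)[C@]1(C)CO[Si](CC)(CC)CC | intermediate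
17 | tert-butyl({(1R,2S,3S,4S)-3-(but-2-yn-1-yl)-2-methyl-4-(propan-2-yl)-2-{[(triethylsilyl)oxy]methyl}cyclopentyl}oxy)dimethylsilane | CC#CC[C@H]1[C@H](C(C)C)C[C@@H](O[Si](C)(C)C(C)(C)C)[C@]1(C)CO[Si](CC)(CC)CC | intermediate
18 | chlorobis(cyclopentadienyl)[(2E)-4-RD-but-2-en-2-yl]zirconium | C/C(=C\C[C@H]1[C@H](C(C)C)C[C@@H](O[Si](C)(C)C(C)(C)C)[C@]1(C)CO[Si](CC)(CC)CC)[Zr](Cl)(C2C=CC=C2)C2C=CC=C2 | intermediate
19 | tert-butyl({(1R,2S,3S,4S)-3-[(2E)-3-iodobut-2-en-1-yl]-2-methyl-4-(propan-2-yl)-2-{[(triethylsilyl)oxy]methyl}cyclopentyl}oxy)dimethylsilane | C/C(I)=C\C[C@H]1[C@H](C(C)C)C[C@@H](O[Si](C)(C)C(C)(C)C)[C@]1(C)CO[Si](CC)(CC)CC | intermediate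
20 | alkenyllithium from 19 (lithium in place of iodine, geometry retained) | C/C([Li])=C\C[C@H]1[C@H](C(C)C)C[C@@H](O[Si](C)(C)C(C)(C)C)[C@]1(C)CO[Si](CC)(CC)CC | intermediate
21 | lithium alkoxide of ethyl 3-[(1S,2R,5S)-2-hydroxy-5-methyl-2-[(2E)-4-RD-but-2-en-2-yl]cyclopentyl]propanoate | CCOC(=O)CC[C@H]1[C@@H](C)CC[C@]1(O[Li])/C(C)=C/C[C@H]2[C@H](C(C)C)C[C@@H](O[Si](C)(C)C(C)(C)C)[C@]2(C)CO[Si](CC)(CC)CC | intermediate
22 | (4aS,5S,7aR)-5-methyl-7a-[(2E)-4-RD-but-2-en-2-yl]hexahydrocyclopenta[b]pyran-2(3H)-one | O=C1CC[C@H]2[C@@H](C)CC[C@]2(O1)/C(C)=C/C[C@H]3[C@H](C(C)C)C[C@@H](O[Si](C)(C)C(C)(C)C)[C@]3(C)CO[Si](CC)(CC)CC | intermediate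
23 | (4aS,5S,7aR)-5-methyl-2-methylidene-7a-[(2E)-4-RD-but-2-en-2-yl]octahydrocyclopenta[b]pyran | C=C1CC[C@H]2[C@@H](C)CC[C@]2(O1)/C(C)=C/C[C@H]3[C@H](C(C)C)C[C@@H](O[Si](C)(C)C(C)(C)C)[C@]3(C)CO[Si](CC)(CC)CC | intermediate
24 | (1S,6S,11S)-7,11-dimethyl-6-(RD-methyl)bicyclo[6.3.0]undec-7-en-4-one | O=C1CC[C@@H]2/C(=C(/C)[C@H](C1)C[C@H]3[C@H](C(C)C)C[C@@H](O[Si](C)(C)C(C)(C)C)[C@]3(C)CO[Si](CC)(CC)CC)CC[C@@H]2C | intermediate
25 | keto aldehyde: 24 with the CH2OSiEt3 group of RD replaced by CHO | O=C1CC[C@@H]2/C(=C(/C)[C@H](C1)C[C@H]3[C@H](C(C)C)C[C@@H](O[Si](C)(C)C(C)(C)C)[C@]3(C)C=O)CC[C@@H]2C | intermediate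
26 | tetracyclic aldol: C9 hydroxy, C1 ketone, C15 OSit-BuMe2 (C8 and C9 configuration not defined) | O=C1CC[C@@H]2/C(=C(/C)[C@H]3C[C@H]4[C@H](C(C)C)C[C@@H](O[Si](C)(C)C(C)(C)C)[C@]4(C)C(O)C13)CC[C@@H]2C | intermediate
27 | tetracyclic enone: C8=C9 alkene conjugated with the C1 ketone, C15 OSit-BuMe2 | O=C1CC[C@@H]2/C(=C(/C)[C@H]3C[C@H]4[C@H](C(C)C)C[C@@H](O[Si](C)(C)C(C)(C)C)[C@]4(C)C=C13)CC[C@@H]2C | intermediate
28 | lithium enolate (C1–OLi, C1=C8) of 29 | [Li]OC1CC[C@@H]2/C(=C(/C)[C@H]3C[C@H]4[C@H](C(C)C)C[C@@H](O[Si](C)(C)C(C)(C)C)[C@]4(C)CC=13)CC[C@@H]2C | intermediate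
29 | tetracyclic C1 ketone with all target stereocenters, C15 OSit-BuMe2 | O=C1CC[C@@H]2/C(=C(/C)[C@H]3C[C@H]4[C@H](C(C)C)C[C@@H](O[Si](C)(C)C(C)(C)C)[C@]4(C)C[C@H]13)CC[C@@H]2C | intermediate
30 | tert-butyldimethylsilyl ether of the target | C=C1CC[C@@H]2/C(=C(/C)[C@H]3C[C@H]4[C@H](C(C)C)C[C@@H](O[Si](C)(C)C(C)(C)C)[C@]4(C)C[C@H]13)CC[C@@H]2C | intermediate
31 | CNP0510481.1 (5-8-6-5 tetracyclic alcohol) | C=C1CC[C@@H]2/C(=C(/C)[C@H]3C[C@H]4[C@H](C(C)C)C[C@@H](O)[C@]4(C)C[C@H]13)CC[C@@H]2C | target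

**Totals and risks**

Total step count: 21. Longest linear sequence: 16 steps (7 to 31, steps 6 to 13 and 14 to 21).

Step 16. The rearrangement may pass in part through the boat-like array and give the C7 epimer, or the enol ether may isomerise into the ring or hydrolyse before it rearranges at 180 °C. Fallback, from 23 back to 24: treatment of 23 with i-Bu3Al in CH2Cl2 at −78 °C to rt should ionise the allylic C5–O bond at low temperature, let the aluminium enolate recombine at C7 and reduce the new ketone in the same flask, giving the cyclooctenol (C1 epimers) F1. Dess–Martin oxidation of F1 then returns 24.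

Step 14. The basic alkenyllithium may enolise 6 (loss of the cis C4/C18 relationship), attack the ester, or add with incomplete facial selectivity. Fallback, from 16 and 6 back to 22:
- The lithium acetylide of 16 (n-BuLi, THF, −78 °C) is added to 6 premixed with LaCl3·2LiCl and quenched cold with AcOH to give the propargylic alcohol F2.
- Hydroxyl-directed trans-hydrostannation ([Cp*RuCl]4, Bu3SnH, CH2Cl2) should place tin on C6 and hydrogen on C7, giving the alkenylstannane F3.
- Methyl-for-tin exchange (MeI, Cu(O2C-2-thienyl), [Ph2PO2][NBu4], Pd(PPh3)4, DMF) gives the hydroxy ester F4, which lactonises (NaOEt cat., THF) to 22.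

Step 9. The allenylstannane may transfer an allenyl instead of a propargyl group or react sluggishly with the trisubstituted enone, and the titanium enolate may fail to capture formaldehyde or the aldol may revert on work-up. Fallback, from 11 back to 16:
- Conjugate allylation (allylmagnesium bromide, CuBr·SMe2, TMSCl, THF, −78 °C) gives the trimethylsilyl enol ether F5.
- Mukaiyama hydroxymethylation (aq CH2O, Sc(OTf)3, THF) gives the β-hydroxy ketone F6.
- Reduction as in step 10 gives the diol F7, and silylation as in step 11 gives the mono-triethylsilyl ether F8 and then the bis-silyl ether F9.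
- Lemieux–Johnson cleavage (OsO4 cat., NaIO4, 2,6-lutidine, dioxane/H2O) gives the aldehyde F10.
- Ohira–Bestmann homologation (dimethyl (1-diazo-2-oxopropyl)phosphonate, K2CO3, MeOH) gives 16.

Further compounds
F1 | step 16 | (1S,6S,11S)-7,11-dimethyl-6-(RD-methyl)bicyclo[6.3.0]undec-7-en-4-ol (C4 epimers) | OC1CC[C@@H]2/C(=C(/C)[C@H](C1)C[C@H]3[C@H](C(C)C)C[C@@H](O[Si](C)(C)C(C)(C)C)[C@]3(C)CO[Si](CC)(CC)CC)CC[C@@H]2C
F2 | step 14 | ethyl 3-[(1S,2R,5S)-2-hydroxy-5-methyl-2-(3-RD-prop-1-yn-1-yl)cyclopentyl]propanoate | CCOC(=O)CC[C@H]1[C@@H](C)CC[C@]1(O)C#CC[C@H]2[C@H](C(C)C)C[C@@H](O[Si](C)(C)C(C)(C)C)[C@]2(C)CO[Si](CC)(CC)CC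
F3 | step 14 | ethyl 3-[(1S,2R,5S)-2-hydroxy-5-methyl-2-[(1Z)-3-RD-1-(tributylstannyl)prop-1-en-1-yl]cyclopentyl]propanoate | CCOC(=O)CC[C@H]1[C@@H](C)CC[C@]1(O)/C([Sn](CCCC)(CCCC)CCCC)=C/C[C@H]2[C@H](C(C)C)C[C@@H](O[Si](C)(C)C(C)(C)C)[C@]2(C)CO[Si](CC)(CC)CC
F4 | step 14 | ethyl 3-[(1S,2R,5S)-2-hydroxy-5-methyl-2-[(2E)-4-RD-but-2-en-2-yl]cyclopentyl]propanoate | CCOC(=O)CC[C@H]1[C@@H](C)CC[C@]1(O)/C(C)=C/C[C@H]2[C@H](C(C)C)C[C@@H](O[Si](C)(C)C(C)(C)C)[C@]2(C)CO[Si](CC)(CC)CC
F5 | step 9 | trimethyl{[(3S,4S)-2-methyl-4-(propan-2-yl)-3-(prop-2-en-1-yl)cyclopent-1-en-1-yl]oxy}silane | C=CC[C@H]1[C@H](C(C)C)CC(O[Si](C)(C)C)=C1C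
F6 | step 9 | (2S,3S,4S)-2-(hydroxymethyl)-2-methyl-4-(propan-2-yl)-3-(prop-2-en-1-yl)cyclopentan-1-one | C=CC[C@H]1[C@H](C(C)C)CC(=O)[C@]1(C)CO
F7 | step 9 | (1R,2S,3S,4S)-2-(hydroxymethyl)-2-methyl-4-(propan-2-yl)-3-(prop-2-en-1-yl)cyclopentan-1-ol | C=CC[C@H]1[C@H](C(C)C)C[C@@H](O)[C@]1(C)CO
F8 | step 9 | (1R,2S,3S,4S)-2-methyl-4-(propan-2-yl)-3-(prop-2-en-1-yl)-2-{[(triethylsilyl)oxy]methyl}cyclopentan-1-ol | C=CC[C@H]1[C@H](C(C)C)C[C@@H](O)[C@]1(C)CO[Si](CC)(CC)CC
F9 | step 9 | tert-butyl({(1R,2S,3S,4S)-2-methyl-4-(propan-2-yl)-3-(prop-2-en-1-yl)-2-{[(triethylsilyl)oxy]methyl}cyclopentyl}oxy)dimethylsilane | C=CC[C@H]1[C@H](C(C)C)C[C@@H](O[Si](C)(C)C(C)(C)C)[C@]1(C)CO[Si](CC)(CC)CC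
F10 | step 9 | 2-RD-acetaldehyde | O=CC[C@H]1[C@H](C(C)C)C[C@@H](O[Si](C)(C)C(C)(C)C)[C@]1(C)CO[Si](CC)(CC)CC
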